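**Balance first.** The charge is conserved: solid substrate, starting material, target and whatever you cannot see add up to what went in. So once the solid is gone, any fall in starting material plus target is material leaving for the unseen.

| setting | dawn | dusk | flask |
|---|---|---|---|
| solid substrate | 0.40 M | 0.60 M | 0.80 M |
| partner | 0.88 M | 0.88 M | 0.880 M |
| free catalyst | 130 mM | 130 mM | 130 mM |
| remark | run made earlier | run made earlier |  |
| time |  |  | 50 min |

| run | time / min | target / % | starting material / % | solid substrate / % |
|---|---|---|---|---|
| dawn | 3.00 | 2.7 | 25.3 | 66.1 |
| dawn | 6.00 | 10.2 | 40.2 | 38.8 |
| dawn | 12.0 | 30.1 | 44.5 | 1.4 |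
| dawn | 20.0 | 40.0 | 15.4 | 0 |
| dawn | 40.0 | 17.4 | 0 | 0 |
| dusk | 3.00 | 1.8 | 17.1 | 76.6 |
| dusk | 6.00 | 5.1 | 26.8 | 59.2 |
| dusk | 12.0 | 20.0 | 34.8 | 26.4 |
| dusk | 20.0 | 31.5 | 32.1 | 1.0 |
| dusk | 40.0 | 23.7 | 4.2 | 0 |

(readings scatter by 1 percentage point)

- the target standing at 50 min, as a percentage of the solid substrate charged
- concentration of starting material in solution at 50 min, in percent of saturation

- given per volume of solution although it is solid: solid substrate
- the numbers in the tables scatter with a standard deviation of 1 percentage point
- at the start none of the solid substrate is in solution
- starting material is what solid substrate becomes in solution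
- starting material means what is dissolved; the solid is not counted in it

**Loss half-life.** In the dawn run that sum drops from 55.4% at 20.0 min to 17.4% at 40.0 min, while target averages 28.7%. Take the exit as first-order in target: that gives 0.0662 min⁻¹, and the time in which unfed target halves, the loss half-life, is 10.5 min.

But is the drop lost, or merely parked on catalyst? One per catalyst, such a store in the dawn run holds 32.5% of the charge, less than the 82.6% missing at 40.0 min. That leaves 50 percentage points unexplained, so I keep the loss.

**Delayed dusk.** Make the dusk run your zero: suppose the flask is that run, delayed. Dusk's solid left at 0.0297 M min⁻¹, so the flask's extra charge costs 6.73 min, which puts the flask 3.27 min past dusk's last reading. Decaying dusk's c(target) over that age gives 14.3% of the flask's charge.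

Yet dusk still held 4.2% starting material, which that figure ignores. Decaying the sum instead gives 16.9%, which overcounts. My bracket is those two figures.

**The forecast.** It says 16.5% target, by “Convolving feed with target loss”; its 8% of saturation comes from a separate step, a slow decay of dissolved starting material. I made no reckoning of saturation.

**The result.** The flask gives 16.7% target and 5.01% of saturation.

    partner + catalyst intermediate A ⇌ catalyst intermediate B (K = 3.30 L mol⁻¹, k = 0.0180 L mol⁻¹ s⁻¹)
    catalyst intermediate C → free catalyst + target (k = 0.700 s⁻¹)
    solid substrate ⇌ starting material, rate k3*(cs3 - [starting material]) while solid is left; crystals form when [starting material] > cs3 (solubility = 0.500 M, k = 0.00170 s⁻¹)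
    catalyst intermediate B ⇌ by-product + catalyst intermediate C (K = 31.0 M, k = 0.0170 s⁻¹)
    target → over-reaction product (k = 0.00130 s⁻¹)
    starting material + free catalyst → catalyst intermediate A (k = 0.0250 L mol⁻¹ s⁻¹)

**Tail rule.** Without the turning of target into over-reaction product the flask holds 91.2% target instead of 16.7%, the main reason. The loss half-life is for unfed target: it takes this flask's 16.7% to 0.609% at 100 min, less than the 1.08% standing there, and this flask at 50 min still holds 3.13% starting material upstream of target. From the dawn reading of 17.4% at 40.0 min it predicts 8.99% at 50 min, and the dawn run stands at 8.72%.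

The data stem from a simulated flask with made-up constants, noise included.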